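**Plan**

- Numbering: ring A is C1 (ketone), C2 (methyl-bearing epoxide carbon), C3 (epoxide CH), C4 (CH2), C5 (side-chain carbon), C6 (tigloyloxy carbon); the chain is C7(=CH2)–C8(=O)–C9=C10–C11(OH)Me2.
- Retrosynthetic cuts, in order: C8–C9 and C7–C8 (C7 enol triflate + CO + vinylstannane), the C1 carbonyl (back to a silylated carbinol), the C6–O tiglate, the C2–C3 epoxide and the C6–O bond (back to a C6 acetyl), then C1–C6 and C4–C5 of ring A.
- Enabling feature: ring A has oxygen on the neighbouring carbons C1 and C6, a methyl on C2 beside the oxidised C2–C3 bond, and trans substituents on C5/C6. This is the imprint of a 1-siloxy-2-methylbutadiene (C1–C4) on an E-configured 3-acetylacrylate (C5, C6), the acetyl being a latent C6 oxygen.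
- Forward order: dienol ether from tiglaldehyde; ring A by catalytic asymmetric Diels–Alder reaction; the oxirane and the C6 acetate in one flask; ester to methyl ketone; tiglate; enol triflate; C1 to the ketone; the C8–C11 unit joined last by carbonylative Stille coupling.
- Stereochemistry: C5, C6 and the temporary C1 centre come from the cycloaddition (chiral boron cation, E-dienophile, endo acetyl); C6–O keeps its configuration through retentive acyl migration; C2/C3 arise by epoxidation anti to the pseudoaxial C1 silyloxy group.

Key step: step 2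

Remark: ring A keeps the target numbering throughout; with C1→C6 drawn clockwise, β is the face towards the viewer (the face of the C5 substituent and the epoxide oxygen) and α the opposite face.

Assumption: the (R)-diphenylprolinol-derived boron catalyst is taken to expose the face of ketone-bound 3 that leads to 4 as drawn; should its complex expose the other face, the (S)-catalyst is used and nothing else changes.

**Route**

Step 1
Reactants: 1 tiglaldehyde, (E)-2-methylbut-2-enal
Product: 2 (1E)-1-(tert-butyldimethylsilyloxy)-2-methylbuta-1,3-diene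
Conditions: TBSOTf, Et3N, Et2O, 0 °C → rt
Reagents that add atoms: tert-butyldimethylsilyl triflate, CC(C)(C)[Si](C)(C)OS(=O)(=O)C(F)(F)F
Why: Silyl dienol ether formation (O-silylation of the enal, then γ-deprotonation of the silyloxocarbenium ion by the amine) should give the less hindered (E)-C1=C2 isomer, with the siloxy group trans to the vinyl group as the cycloaddition requires.

Step 2
Reactants: 2 (1E)-1-(tert-butyldimethylsilyloxy)-2-methylbuta-1,3-diene; 3 ethyl (E)-4-oxopent-2-enoate
Product: 4 ethyl (1R,5S,6S)-6-acetyl-5-(tert-butyldimethylsilyloxy)-4-methylcyclohex-3-ene-1-carboxylate (route numbering: 1α-OTBS; C2-methyl; C2=C3; 5β-CO2Et; 6α-acetyl)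
Conditions: (R)-3,3-diphenyl-1-(2-methylphenyl)tetrahydro-1H,3H-pyrrolo[1,2-c][1,3,2]oxazaborole (20 mol %), (CF3SO2)2NH (16 mol %), CH2Cl2, −78 °C, slow addition of 2
Reagents that add atoms: none
Why: A concerted, asynchronous normal-demand [4+2] cycloaddition catalysed by a chiral boron Lewis acid, the closest known type being the oxazaborolidinium-catalysed Diels–Alder reaction of enones with oxygenated dienes. The cation binds the more basic ketone oxygen of 3, so the β-carbon (future C5, bearing CO2Et) is the electrophilic terminus and pairs with the unsubstituted, most nucleophilic diene terminus C4, while the siloxy-bearing C1 joins the acetyl-bearing C6. Ring A closes by intermolecular [4+2] cycloaddition as a six-membered carbocycle through the two σ-bonds C4–C5 and C1–C6, suprafacially on both partners. The trans C5/C6 relationship follows from the E-alkene of 3, the C1 configuration (OTBS cis to acetyl) from the endo position of the boron-bound acetyl group relative to the E-diene, and the absolute configuration of all three centres from the diphenylprolinol framework covering one face of the coordinated s-trans enone. The step needs regioselectivity, endo selectivity and facial selectivity, secured in that order by the higher Lewis basicity of the ketone over the ester, by secondary overlap of the activated acetyl group, and by the catalyst.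

Step 3
Reactants: 4 Diels–Alder adduct
Product: 6 ethyl 6α-acetoxy-1α-(tert-butyldimethylsilyloxy)-2β,3β-epoxy-2-methylcyclohexane-5β-carboxylate, via epoxy ketone 5 (not isolated)
Conditions: mCPBA (1.2 equiv), NaHCO3, CH2Cl2, 0 °C; then mCPBA (3 equiv), Na2HPO4, rt → 40 °C
Reagents that add atoms: meta-chloroperbenzoic acid, O=C(OO)c1cccc(Cl)c1
Why: Prilezhaev epoxidation of the electron-rich trisubstituted C2=C3 alkene should come first and take place on the β face, opposite the C1–OTBS group that allylic 1,2-strain with the C2 methyl holds pseudoaxial on the α face (this sets C2 and C3), after which the slower Baeyer–Villiger oxidation of the methyl ketone moves the secondary C6 in preference to methyl with retention to give the 6α-acetate.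

Step 4
Reactants: 6 epoxy acetate
Product: 8 Weinreb amide with free 6α-hydroxyl [5β-C(O)N(OMe)Me; 1α-OTBS; 2β,3β-epoxide], via hydroxy ester 7 (not isolated)
Conditions: Me(MeO)NH·HCl (5 equiv), iPrMgCl (10 equiv), THF, −20 → 0 °C; aq NH4Cl
Reagents that add atoms: N,O-dimethylhydroxylamine hydrochloride, CNOC.Cl
Why: Ester aminolysis by the chloromagnesium amide of N,O-dimethylhydroxylamine (Weinreb amide formation from esters) should first cleave the unhindered acetate, leaving a C6 alkoxide that cannot be lost by β-elimination, and then convert the ethyl ester, with no stereocentre touched and C5 held in its favoured equatorial arrangement trans to C6–O.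

Step 5
Reactants: 8 hydroxy Weinreb amide
Product: 9 5β-acetyl-1α-(tert-butyldimethylsilyloxy)-2β,3β-epoxy-2-methylcyclohexan-6α-ol (β-hydroxy methyl ketone)
Conditions: MeMgCl (3.5 equiv), THF, −20 → 0 °C; aq NH4Cl
Reagents that add atoms: methylmagnesium chloride, C[Mg]Cl
Why: Weinreb ketone synthesis, in which the chelated tetrahedral adduct resists a second addition and releases the methyl ketone only on mild work-up, one equivalent of Grignard reagent being spent on the free hydroxyl and the hindered, oxygen-deactivated epoxide staying closed at this temperature.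

Step 6
Reactants: 9 β-hydroxy methyl ketone; 10 tiglic acid
Product: 12 6α-tiglate of 9 [5β-acetyl; 1α-OTBS; 2β,3β-epoxide], via mixed anhydride 11 (not isolated)
Conditions: 10, 2,4,6-Cl3C6H2COCl, Et3N, toluene, rt; then 9, 4-(dimethylamino)pyridine, 0 °C → rt
Reagents that add atoms: none
Why: Yamaguchi esterification, in which the acylpyridinium ion formed from the mixed anhydride acylates the hindered secondary C6 hydroxyl with retention at C6 and without change of the (E)-tiglate geometry, under amine bases too weak to enolise the ketone toward C5.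

Step 7
Reactants: 12 tiglate methyl ketone
Product: 14 enol triflate [5β-(1-triflyloxyvinyl); 6α-O-tigloyl; 1α-OTBS; 2β,3β-epoxide], via potassium enolate 13 (not isolated)
Conditions: KN(SiMe3)2 (1.1 equiv), THF, −78 °C, 15 min; then N-(5-chloropyridin-2-yl)bis(trifluoromethanesulfonyl)imide, −78 °C
Reagents that add atoms: N-(5-chloropyridin-2-yl)bis(trifluoromethanesulfonyl)imide, O=S(=O)(N(c1ccc(Cl)cn1)S(=O)(=O)C(F)(F)F)C(F)(F)F
Why: Kinetic enolate O-triflation, in which the bulky amide base removes a proton from the unhindered methyl group rather than from the tertiary C5–H and the highly reactive pyridyl triflimide sulfonylates the enolate oxygen at −78 °C before it can attack the neighbouring tiglate, which has no α-hydrogen of its own.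

Step 8
Reactants: 14 enol triflate
Product: 15 1α-alcohol [5β-(1-triflyloxyvinyl); 6α-O-tigloyl; 2β,3β-epoxide]
Conditions: HF·pyridine, pyridine, THF, 0 °C → rt
Reagents that add atoms: none
Why: Fluoride-mediated silyl ether cleavage under buffered, weakly acidic conditions should free the C1 hydroxyl while the enol triflate and the oxygen-deactivated epoxide persist and the base-promoted 1,2-shift of the cis tiglate is suppressed.

Step 9
Reactants: 15 C1 alcohol
Product: 16 epoxy ketone enol triflate [C1=O; 2β,3β-epoxide; 5β-(1-triflyloxyvinyl); 6α-O-tigloyl]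
Conditions: Dess–Martin periodinane, NaHCO3, CH2Cl2, 0 °C → rt
Reagents that add atoms: none
Why: Dess–Martin oxidation of the secondary alcohol under buffered, non-basic conditions should give the α,β-epoxy ketone without epimerising C6, whose trans arrangement to C5 is in any case the stable one.

Step 10
Reactants: 17 2-methylbut-3-yn-2-ol
Product: 18 (E)-2-methyl-4-(tributylstannyl)but-3-en-2-ol
Conditions: Bu3SnH, PdCl2(PPh3)2 (1 mol %), THF, 0 °C → rt
Reagents that add atoms: tributyltin hydride, CCCC[SnH](CCCC)CCCC
Why: Palladium-catalysed hydrostannation of a terminal alkyne adds H and Sn syn, which fixes the E geometry, and the bulky tertiary carbinol directs tin to the terminal carbon.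

Step 11
Reactants: 16 epoxy ketone enol triflate; 18 (E)-vinylstannane
Product: 19 target, (1S,3S,4S,6S)-4-[(4E)-6-hydroxy-6-methyl-3-oxohepta-1,4-dien-2-yl]-1-methyl-2-oxo-7-oxabicyclo[4.1.0]heptan-3-yl (2E)-2-methylbut-2-enoate
Conditions: CO (1 atm), Pd(PPh3)4 (5 mol %), LiCl (3 equiv), THF, 50 °C
Reagents that add atoms: carbon monoxide, [C-]#[O+]
Why: Carbonylative Stille coupling (oxidative addition of the enol triflate to zerovalent palladium, CO insertion to the acyl complex, tin-to-palladium transfer of the vinyl group with retention of its E geometry, reductive elimination) should form C7–C8 and C8–C9 under neutral conditions that leave the epoxy ketone, the tiglate and the free tertiary alcohol alone.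

**Compound list**

1 | tiglaldehyde, (E)-2-methylbut-2-enal | C/C=C(\C)C=O | starting material
2 | (1E)-1-(tert-butyldimethylsilyloxy)-2-methylbuta-1,3-diene | C=C/C(C)=C/O[Si](C)(C)C(C)(C)C | intermediate
3 | ethyl (E)-4-oxopent-2-enoate | CCOC(=O)/C=C/C(C)=O | starting material
4 | ethyl (1R,5S,6S)-6-acetyl-5-(tert-butyldimethylsilyloxy)-4-methylcyclohex-3-ene-1-carboxylate (Diels–Alder adduct) | CCOC(=O)[C@@H]1CC=C(C)[C@@H](O[Si](C)(C)C(C)(C)C)[C@H]1C(C)=O | intermediate
5 | 2β,3β-epoxide of 4 (epoxy ketone, not isolated) | CCOC(=O)[C@@H]1C[C@@H]2O[C@]2(C)[C@@H](O[Si](C)(C)C(C)(C)C)[C@H]1C(C)=O | intermediate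
6 | ethyl 6α-acetoxy-1α-(tert-butyldimethylsilyloxy)-2β,3β-epoxy-2-methylcyclohexane-5β-carboxylate | CCOC(=O)[C@@H]1C[C@@H]2O[C@]2(C)[C@@H](O[Si](C)(C)C(C)(C)C)[C@H]1OC(C)=O | intermediate
7 | ethyl 1α-(tert-butyldimethylsilyloxy)-2β,3β-epoxy-6α-hydroxy-2-methylcyclohexane-5β-carboxylate (not isolated) | CCOC(=O)[C@@H]1C[C@@H]2O[C@]2(C)[C@@H](O[Si](C)(C)C(C)(C)C)[C@H]1O | intermediate
8 | N-methoxy-N-methyl amide corresponding to 7 (hydroxy Weinreb amide) | CON(C)C(=O)[C@@H]1C[C@@H]2O[C@]2(C)[C@@H](O[Si](C)(C)C(C)(C)C)[C@H]1O | intermediate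
9 | 5β-acetyl-1α-(tert-butyldimethylsilyloxy)-2β,3β-epoxy-2-methylcyclohexan-6α-ol | CC(=O)[C@@H]1C[C@@H]2O[C@]2(C)[C@@H](O[Si](C)(C)C(C)(C)C)[C@H]1O | intermediate
10 | tiglic acid, (E)-2-methylbut-2-enoic acid | C/C=C(\C)C(=O)O | starting material
11 | tiglic 2,4,6-trichlorobenzoic anhydride (not isolated) | C/C=C(\C)C(=O)OC(=O)c1c(Cl)cc(Cl)cc1Cl | intermediate
12 | 6α-tiglate of 9 | CC(=O)[C@@H]1C[C@@H]2O[C@]2(C)[C@@H](O[Si](C)(C)C(C)(C)C)[C@H]1OC(=O)/C(C)=C/C | intermediate
13 | potassium enolate of 12 on the methyl side (not isolated) | [K+].C=C([O-])[C@@H]1C[C@@H]2O[C@]2(C)[C@@H](O[Si](C)(C)C(C)(C)C)[C@H]1OC(=O)/C(C)=C/C | intermediate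
14 | enol triflate: 5β-(1-triflyloxyvinyl), 6α-O-tigloyl, 1α-OTBS, 2β,3β-epoxide | C=C(OS(=O)(=O)C(F)(F)F)[C@@H]1C[C@@H]2O[C@]2(C)[C@@H](O[Si](C)(C)C(C)(C)C)[C@H]1OC(=O)/C(C)=C/C | intermediate
15 | 1α-alcohol from 14 | C=C(OS(=O)(=O)C(F)(F)F)[C@@H]1C[C@@H]2O[C@]2(C)[C@@H](O)[C@H]1OC(=O)/C(C)=C/C | intermediate
16 | C1 ketone from 15 (epoxy ketone enol triflate) | C=C(OS(=O)(=O)C(F)(F)F)[C@@H]1C[C@@H]2O[C@]2(C)C(=O)[C@H]1OC(=O)/C(C)=C/C | intermediate
17 | 2-methylbut-3-yn-2-ol | CC(C)(O)C#C | starting material
18 | (E)-2-methyl-4-(tributylstannyl)but-3-en-2-ol | CC(C)(O)/C=C/[Sn](CCCC)(CCCC)CCCC | intermediate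
19 | CNP0263368.1, (1S,3S,4S,6S)-4-[(4E)-6-hydroxy-6-methyl-3-oxohepta-1,4-dien-2-yl]-1-methyl-2-oxo-7-oxabicyclo[4.1.0]heptan-3-yl (2E)-2-methylbut-2-enoate | C=C(C(=O)/C=C/C(C)(C)O)[C@@H]1C[C@@H]2O[C@]2(C)C(=O)[C@H]1OC(=O)/C(C)=C/C | target

**Step count**

Total: 11 steps. Longest linear sequence: 10 steps (steps 1–9 and 11, from tiglaldehyde); step 10 is a one-step side branch.

**Steps most likely to fail**

Step 2 (cycloaddition). The acid-sensitive dienol ether may be protodesilylated or may add stepwise in a Mukaiyama–Michael sense instead of cycloadding. Facial or regiochemical control may also erode because the dienophile offers two carbonyl groups to boron. Fallback (racemic cycloaddition, then classical resolution), setting out from 2 and 3: the achiral Lewis acid Me2AlCl (CH2Cl2, −78 °C), which also binds the ketone, should give the same regio- and endo-isomer as racemic adduct F1. The conditions of steps 3 and 4 then give racemic epoxy acetate F2 and racemic hydroxy Weinreb amide F3. Esterification of the C6 hydroxyl with (S)-O-methylmandelic acid (DCC, 4-(dimethylamino)pyridine, CH2Cl2) and chromatographic separation give (S)-O-methylmandelate F4 of the required ring configuration, apart from its diastereomeric mandelate F5, which is discarded. Excess MeMgCl (THF, 0 °C) converts the Weinreb amide of F4 into the methyl ketone and at the same time removes the mandelate, and the route is rejoined at 9.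

Step 7 (enol triflate). The C6 tigloyl group may be transferred to the neighbouring enolate (on oxygen or carbon), or enolisation toward C5 may be followed by β-elimination of the acyloxy group. Fallback (the tiglate is introduced only after the triflate), setting out from 9: silylation (Et3SiOTf, 2,6-lutidine, CH2Cl2, −78 °C) gives triethylsilyl ether F6, which has no acyl group beside the enolate. KN(SiMe3)2 and the pyridyl triflimide then give bis-silylated enol triflate F7. The more labile triethylsilyl group is removed selectively (HF·pyridine, pyridine, THF, 0 °C, short contact) to give hydroxy enol triflate F8, and Yamaguchi acylation with mixed anhydride 11 returns to the route at 14.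

Step 11 (carbonylative coupling). Direct coupling may outrun CO insertion, the epoxy ketone may isomerise under palladium or be opened by chloride, and free phosphine may add to the exo-methylene enone. Fallback (C8 introduced as an aldehyde carbon instead of CO), setting out from 14, before C1 is oxidised, so that no epoxy ketone meets divalent chromium: a Nozaki–Hiyama–Kishi coupling (CrCl2, NiCl2 1 mol %, DMF, rt) with (E)-4-hydroxy-4-methylpent-2-enal F9 should give bis-allylic alcohol F10 as a mixture of C8 epimers of no consequence. F9 is made by cross-metathesis of 2-methylbut-3-en-2-ol with crotonaldehyde using the second-generation Grubbs catalyst. HF·pyridine then removes the silyl group to give triol F11, and Dess–Martin periodinane oxidises both secondary hydroxyls (C1 and C8) in one operation, the tertiary C11 alcohol being inert, to arrive at 19.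

Further compounds
F1 | step 2 | racemic 4 (racemate; one enantiomer written) | CCOC(=O)[C@@H]1CC=C(C)[C@@H](O[Si](C)(C)C(C)(C)C)[C@H]1C(C)=O
F2 | step 2 | racemic 6 (racemate; one enantiomer written) | CCOC(=O)[C@@H]1C[C@@H]2O[C@]2(C)[C@@H](O[Si](C)(C)C(C)(C)C)[C@H]1OC(C)=O
F3 | step 2 | racemic 8 (racemate; one enantiomer written) | CON(C)C(=O)[C@@H]1C[C@@H]2O[C@]2(C)[C@@H](O[Si](C)(C)C(C)(C)C)[C@H]1O
F4 | step 2 | (S)-O-methylmandelate of 8 | CON(C)C(=O)[C@@H]1C[C@@H]2O[C@]2(C)[C@@H](O[Si](C)(C)C(C)(C)C)[C@H]1OC(=O)[C@@H](OC)c1ccccc1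
F5 | step 2 | (S)-O-methylmandelate of the enantiomer of 8 (discarded diastereomer) | CON(C)C(=O)[C@H]1C[C@H]2O[C@@]2(C)[C@H](O[Si](C)(C)C(C)(C)C)[C@@H]1OC(=O)[C@@H](OC)c1ccccc1
F6 | step 7 | 6α-triethylsilyl ether of 9 | CC(=O)[C@@H]1C[C@@H]2O[C@]2(C)[C@@H](O[Si](C)(C)C(C)(C)C)[C@H]1O[Si](CC)(CC)CC
F7 | step 7 | enol triflate with 1α-OTBS and 6α-OSiEt3 | C=C(OS(=O)(=O)C(F)(F)F)[C@@H]1C[C@@H]2O[C@]2(C)[C@@H](O[Si](C)(C)C(C)(C)C)[C@H]1O[Si](CC)(CC)CC
F8 | step 7 | enol triflate with 1α-OTBS and free 6α-hydroxyl | C=C(OS(=O)(=O)C(F)(F)F)[C@@H]1C[C@@H]2O[C@]2(C)[C@@H](O[Si](C)(C)C(C)(C)C)[C@H]1O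
F9 | step 11 | (E)-4-hydroxy-4-methylpent-2-enal | CC(C)(O)/C=C/C=O
F10 | step 11 | C8 carbinol (both epimers) with 1α-OTBS and 6α-O-tigloyl | C=C(C(O)/C=C/C(C)(C)O)[C@@H]1C[C@@H]2O[C@]2(C)[C@@H](O[Si](C)(C)C(C)(C)C)[C@H]1OC(=O)/C(C)=C/C
F11 | step 11 | C1,C8,C11-triol with 6α-O-tigloyl | C=C(C(O)/C=C/C(C)(C)O)[C@@H]1C[C@@H]2O[C@]2(C)[C@@H](O)[C@H]1OC(=O)/C(C)=C/C
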